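**Plan**

1. Labels: core ring C1 (epoxide carbon carrying the chain), C2 (epoxide CH), C3 and C6 (carbinols), C4=C5 (CH2OH on C4); chain C7 (carbinol), C8=C9 (methyl on C9), C10=C11; terpene ring C1' (carries C11), C2' (CMe2), C3' (carbinol), C6' (tertiary carbinol).
2. Retrosynthesis: after the five silyl ethers, the C7–C8 and C9–C10 bonds are cut together, leaving a core epoxy aldehyde (C7 as CHO), propyne (C8, C9, CH3) and a terpene (E)-vinyl iodide (C10, C11, ring). The iodide goes back by Takai olefination and epoxide-initiated cyclization to geranyl acetate; the aldehyde goes back by retro-Diels–Alder unmasking to a 2,5-disubstituted benzoquinone and cyclopentadiene.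
3. Enabling feature: the trisubstituted C8=C9 alkene has its methyl on C9 and holds C7 cis to C10. This is the pattern left when a C10–Cu bond adds syn across propyne and the new C8–Cu bond is captured by the aldehyde. The 7-oxabicyclo[4.1.0]heptene core and the trimethylcyclohexane ring are complete beforehand, and no ring forms in the union.
4. Forward order: the cyclohexane ring arises first (radical cyclization). The core six-membered ring comes from the quinone; it is carried as a cyclopentadiene adduct while the epoxide and both carbinols are installed, then released. The chain is joined last in one three-component step.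
5. Stereochemistry: C3' from the Shi epoxidation; C1' from the chair cyclization; C6' from equatorial epoxidation. Core C1, C2, C3, C6 come from the Diels–Alder catalyst and the convex face of the adduct. C7 comes from chelation-controlled addition. C10=C11 (E) comes from the Takai reaction and C8=C9 (Z) from syn carbocupration.
6. End game: one buffered fluoride desilylation.

Key step: step 19

Assumption: the (S)-oxazaborolidinium catalyst of step 11 is taken to give the adduct enantiomer drawn for 14; if the facial sense is the reverse, the (R)-catalyst is used and nothing else changes.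

**Terpene half**

Step 1
Reactants: 1 geranyl acetate
Product: 2 (R)-6,7-epoxygeranyl acetate, (2E)-5-[(2R)-3,3-dimethyloxiran-2-yl]-3-methylpent-2-en-1-yl acetate
Conditions: 1,2:4,5-di-O-isopropylidene-β-D-erythro-2,3-hexodiulo-2,6-pyranose (Shi ketone, 0.3 equiv), Oxone (2KHSO5·KHSO4·K2SO4), K2CO3, Bu4NHSO4, MeCN/CH2(OMe)2/aq. Na2B4O7 buffer, 0 °C
Reagents that add atoms: potassium peroxymonosulfate (active part of Oxone), SMILES [K+].[O-]S(=O)(=O)OO
Why: Shi dioxirane epoxidation, in which the electron-rich 6,7-alkene reacts ahead of the 2,3-alkene deactivated by the allylic acetate, and the spiro transition state of the D-fructose-derived ketone delivers oxygen to the face that gives the (R)-epoxide, the source of C3'.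

Step 2
Reactants: 2 (R)-6,7-epoxygeranyl acetate
Product: 3 [(1S,3R)-3-hydroxy-2,2-dimethyl-6-methylidenecyclohexyl]methyl acetate (hydroxyl and acetoxymethyl cis)
Conditions: Cp2TiCl2 (2.2 equiv), Mn dust (8 equiv), THF, rt, slow addition of 2; 1 M HCl work-up
Reagents that add atoms: none
Why: Titanocene-mediated radical epoxypolyene cyclization, in which Cp2TiCl (trivalent titanium) opens the epoxide at the tertiary carbon, the radical closes 6-endo through a chair with the titanium alkoxide and the acetoxymethyl group equatorial (setting C1' cis to the C3' oxygen), and a second Cp2TiCl traps the tertiary radical and eliminates to the exocyclic alkene.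

Step 3
Reactants: 3 exocyclic alkene
Product: 4 [(3R,4S,6R)-6-hydroxy-5,5-dimethyl-1-oxaspiro[2.5]octan-4-yl]methyl acetate (epoxide oxygen equatorial, trans to the acetoxymethyl group)
Conditions: mCPBA, NaHCO3, CH2Cl2, 0 °C
Reagents that add atoms: 3-chloroperoxybenzoic acid, SMILES OOC(=O)c1cccc(Cl)c1
Why: Prilezhaev epoxidation, in which the axial methyl of C2' blocks the axial trajectory (1,3-diaxial) so that the peracid enters equatorially and the new C–O bond at C6' is equatorial, as in the epoxidation of albicanyl acetate.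

Step 4
Reactants: 4 spiro-epoxide
Product: 5 (1R,2S,4R)-2-(hydroxymethyl)-1,3,3-trimethylcyclohexane-1,4-diol
Conditions: LiAlH4 (3 equiv), THF, 0 → 40 °C; aqueous NaOH work-up
Reagents that add atoms: none
Why: Hydride opens the spiro-epoxide by SN2 attack at its unhindered CH2 terminus, leaving the tertiary alcohol with the configuration fixed in step 3, and the same reagent cleaves the acetate.

Step 5
Reactants: 5 triol
Product: 6 (1R,2S,4R)-1,3,3-trimethyl-1,4-bis(triethylsilyloxy)-2-[(triethylsilyloxy)methyl]cyclohexane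
Conditions: Et3SiOTf (4 equiv), 2,6-lutidine (6 equiv), CH2Cl2, −78 → 0 °C
Reagents that add atoms: triethylsilyl triflate, SMILES CC[Si](CC)(CC)OS(=O)(=O)C(F)(F)F
Why: Silyl triflate with 2,6-lutidine is reactive enough to silylate the tertiary and the neopentylic hydroxyls as well as the secondary one, and no stereocentre is touched.

Step 6
Reactants: 6 tris(triethylsilyl) ether
Product: 7 (1R,3R,6R)-2,2,6-trimethyl-3,6-bis(triethylsilyloxy)cyclohexane-1-carbaldehyde
Conditions: (COCl)2 (3 equiv), DMSO (6 equiv), CH2Cl2, −78 → −30 °C; Et3N, −78 → 0 °C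
Reagents that add atoms: none
Why: Swern oxidation of a primary triethylsilyl ether, which is cleaved by chlorodimethylsulfonium chloride and oxidized directly to the aldehyde while the secondary and tertiary triethylsilyl ethers survive, the formyl group staying in its equatorial, thermodynamically preferred position.

Step 7
Reactants: 7 aldehyde
Product: 8 (1R,2R,4R)-2-[(E)-2-iodoethenyl]-1,3,3-trimethyl-1,4-bis(triethylsilyloxy)cyclohexane
Conditions: CrCl2 (8 equiv), CHI3 (3 equiv), THF/1,4-dioxane, 0 °C → rt
Reagents that add atoms: iodoform, SMILES IC(I)I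
Why: Takai olefination, in which the geminal dichromium species from CHI3 and CrCl2 adds to the aldehyde and eliminates to the (E)-vinyl iodide under non-basic conditions that spare the β-silyloxy aldehyde from elimination or epimerization.

**Core half**

Step 8
Reactants: 9 2,5-dimethoxyterephthalaldehyde
Product: 10 2,5-dimethoxy-1,4-benzenedimethanol
Conditions: NaBH4, MeOH/THF, 0 °C
Reagents that add atoms: none
Why: Borohydride reduction of both aryl aldehydes to the benzylic alcohols.

Step 9
Reactants: 10 diol
Product: 11 1,4-bis[(tert-butyldimethylsilyloxy)methyl]-2,5-dimethoxybenzene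
Conditions: TBSCl (2.4 equiv), imidazole (5 equiv), DMF, rt
Reagents that add atoms: tert-butyldimethylsilyl chloride, SMILES CC(C)(C)[Si](C)(C)Cl
Why: Imidazole-promoted silylation of two unhindered primary benzylic alcohols.

Step 10
Reactants: 11 bis-silyl ether
Product: 12 2,5-bis[(tert-butyldimethylsilyloxy)methyl]-1,4-benzoquinone
Conditions: (NH4)2Ce(NO3)6 (2.5 equiv), MeCN/H2O, 0 °C, 10 min
Reagents that add atoms: water, SMILES O
Why: Oxidative demethylation of a para-dimethoxyarene by two one-electron oxidations and capture by water gives the para-quinone, and the short contact at 0 °C is chosen to spare the primary silyl ethers.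

Step 11
Reactants: 12 quinone; 13 cyclopentadiene
Product: 14 endo adduct, 2,5-bis[(tert-butyldimethylsilyloxy)methyl]tricyclo[6.2.1.0(2,7)]undeca-4,9-diene-3,6-dione (cis ring fusion, enedione ring under the C9=C10 bond, enantiomer as in the SMILES)
Conditions: (S)-1-(2-methylphenyl)-3,3-diphenyltetrahydro-1H,3H-pyrrolo[1,2-c][1,3,2]oxazaborole (0.2 equiv), HNTf2 (0.18 equiv), 13 (5 equiv), CH2Cl2, −78 °C
Reagents that add atoms: none
Why: Catalytic enantioselective Diels–Alder reaction with a cationic oxazaborolidine, in which the two C=C bonds of the C2-symmetric quinone are equivalent, the catalyst bound to one carbonyl oxygen shields one face, and endo suprafacial addition sets the four new stereocentres (two ring-fusion carbons, two bridgeheads) in one relative and one absolute sense.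

Step 12
Reactants: 14 adduct
Product: 15 exo-4,5-epoxide of 14 (oxygen on the convex face, on the side of the C2 silyloxymethyl group and the C7 hydrogen)
Conditions: tBuOOH (in decane, 2 equiv), DBU (1.2 equiv), CH2Cl2, 0 °C
Reagents that add atoms: tert-butyl hydroperoxide, SMILES CC(C)(C)OO
Why: Weitz–Scheffer nucleophilic epoxidation, in which tert-butylperoxide adds to the enedione from the convex face of the cis-fused tricycle (the concave face lies under the norbornene bridge) and closes to the epoxide that becomes C1–O–C2, a silyloxide being too poor a leaving group for elimination from the enolate.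

Step 13
Reactants: 15 epoxy dione
Product: 16 endo,endo-3,6-diol of 15 (both hydroxyls on the concave face, cis to each other and trans to the epoxide)
Conditions: NaBH4 (3 equiv), MeOH/CH2Cl2, −40 → 0 °C
Reagents that add atoms: none
Why: Hydride reaches both ketones from the open convex face, so both new carbinols (core C3 and C6) carry endo hydroxyls trans to the epoxide, as known for epoxides of cyclopentadiene–benzoquinone adducts.

Step 14
Reactants: 16 diol
Product: 17 3,6-bis(tert-butyldimethylsilyl) ether of 16
Conditions: TBSOTf (3 equiv), 2,6-lutidine (5 equiv), CH2Cl2, 0 °C → rt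
Reagents that add atoms: tert-butyldimethylsilyl triflate, SMILES CC(C)(C)[Si](C)(C)OS(=O)(=O)C(F)(F)F
Why: Silyl triflate silylation is forceful enough for the two hindered endo hydroxyls and leaves the epoxide intact in the presence of 2,6-lutidine.

Step 15
Reactants: 17 tetrasilyl tricycle
Product: 18 (1S,2S,5R,6S)-2,5-bis(tert-butyldimethylsilyloxy)-1,4-bis[(tert-butyldimethylsilyloxy)methyl]-7-oxabicyclo[4.1.0]hept-3-ene
Conditions: Ph2O, 240 °C, N2 stream
Reagents that add atoms: none
Why: Thermal retro-Diels–Alder reaction, in which loss of volatile cyclopentadiene regenerates the C4=C5 alkene bearing the silyloxymethyl group and leaves the four oxygenated stereocentres untouched.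

Step 16
Reactants: 18 tetrasilyl ether
Product: 19 [(1S,2S,5R,6S)-2,5-bis(tert-butyldimethylsilyloxy)-7-oxabicyclo[4.1.0]hept-3-ene-1,4-diyl]dimethanol
Conditions: HF·pyridine, pyridine, THF, 0 °C
Reagents that add atoms: none
Why: Buffered HF·pyridine removes primary tert-butyldimethylsilyl ethers faster than the two hindered secondary ones and does not open the epoxide.

Step 17
Reactants: 19 diol
Product: 20 [(1S,2S,5R,6S)-2,5-bis(tert-butyldimethylsilyloxy)-4-[(tert-butyldimethylsilyloxy)methyl]-7-oxabicyclo[4.1.0]hept-3-en-1-yl]methanol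
Conditions: TBSCl (1.05 equiv), imidazole (2 equiv), CH2Cl2, −40 → −20 °C
Reagents that add atoms: tert-butyldimethylsilyl chloride, SMILES CC(C)(C)[Si](C)(C)Cl
Why: Steric differentiation of two primary alcohols, the allylic CH2OH on the sp2 carbon C4 being silylated ahead of the neopentylic CH2OH on the quaternary epoxide carbon C1, which is flanked by a silyl ether.

Step 18
Reactants: 20 epoxy alcohol
Product: 21 (1S,2S,5R,6S)-2,5-bis(tert-butyldimethylsilyloxy)-4-[(tert-butyldimethylsilyloxy)methyl]-7-oxabicyclo[4.1.0]hept-3-ene-1-carbaldehyde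
Conditions: Dess–Martin periodinane (1.5 equiv), NaHCO3, CH2Cl2, 0 °C → rt
Reagents that add atoms: none
Why: Dess–Martin oxidation under buffered conditions gives the epoxy aldehyde, which has no α-hydrogen and therefore cannot epimerize.

**Union and end game**

Step 19
Reactants: 8 terpene (E)-vinyl iodide; 22 propyne; 21 core epoxy aldehyde
Product: 27 pentasilyl ether of the target (C7 hydroxyl free), via alkenyllithium 23 (not isolated), via alkenylcopper 24 (not isolated), via dienylcopper 25 (not isolated), via thienylcuprate 26 (not isolated)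
Conditions: 8 (1.3 equiv), tBuLi (2.6 equiv), Et2O, −78 °C; CuBr·SMe2 (1.3 equiv), MgBr2·OEt2 (1.3 equiv), Et2O/Me2S, −45 °C; 22 (6 equiv), −25 °C, then excess 22 removed under reduced pressure at −40 °C; 2-thienyllithium (1.3 equiv), THF, −78 °C; 21 (1.0 equiv), −78 → −40 °C; aq. NH4Cl/NH3
Reagents that add atoms: none
Why: Proposed new method: iodine–lithium exchange and transmetalation give an (E)-alkenylcopper·MgBr2 reagent whose C10–Cu bond should add syn across propyne through a π-complex and a four-centre transition state, copper going to the terminal carbon C8 and C10 to the methyl-bearing carbon C9, so that copper, and later C7, end cis to C10; the closest known reactions are the Normant syn carbocupration of 1-alkynes by alkylcopper·MgBr2 reagents and the addition of alkenylcuprates to ethyne, and the new element is the transfer of an sp2 carbon to a substituted 1-alkyne, for which the small methyl group, the non-basic monoorganocopper (no deprotonation of propyne), the dimethyl sulfide medium and the excess of alkyne are relied on. The (Z)-dienylcopper is inert to aldehydes and is therefore converted by 2-thienyllithium into a dienyl(2-thienyl)cuprate, which transfers only the dienyl group to the aldehyde carbon in a 1,2-addition of the Gilman cuprate type. No ring is closed. The Z geometry of C8=C9 follows from the syn addition and the configurational stability of alkenylcopper species at low temperature; the one new stereocentre C7 is set by chelation control, magnesium (or lithium) bridging the aldehyde oxygen and the epoxide oxygen so that the nucleophile enters past the C2–H flank and away from the C6 silyl ether, which gives the (S)-carbinol. The step needs regioselective carbocupration (copper terminal), chemoselectivity for the aldehyde over the epoxide and facial selectivity at the carbonyl; these rest on the steric bias of the 1-alkyne, on the low temperature at which cuprates add to aldehydes much faster than they open a hindered trisubstituted epoxide, and on the silyl ether at C6.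

Step 20
Reactants: 27 pentasilyl ether
Product: 28 target
Conditions: Bu4NF (10 equiv), AcOH (10 equiv), THF, 0 °C → rt
Reagents that add atoms: none
Why: Fluoride cleaves the three tert-butyldimethylsilyl and two triethylsilyl ethers, and the acetic acid buffer keeps the liberated alkoxides protonated so that no Payne rearrangement of the epoxy alcohols occurs.

**Compound list**

1 | geranyl acetate | CC(C)=CCC/C(C)=C/COC(C)=O | starting material
2 | (R)-6,7-epoxygeranyl acetate | CC1(C)O[C@@H]1CC/C(C)=C/COC(C)=O | intermediate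
3 | [(1S,3R)-3-hydroxy-2,2-dimethyl-6-methylidenecyclohexyl]methyl acetate | CC(=O)OC[C@@H]1C(C)(C)[C@H](O)CCC1=C | intermediate
4 | [(3R,4S,6R)-6-hydroxy-5,5-dimethyl-1-oxaspiro[2.5]octan-4-yl]methyl acetate | CC(=O)OC[C@@H]1C(C)(C)[C@H](O)CC[C@@]12OC2 | intermediate
5 | (1R,2S,4R)-2-(hydroxymethyl)-1,3,3-trimethylcyclohexane-1,4-diol | OC[C@@H]1C(C)(C)[C@H](O)CC[C@@]1(C)O | intermediate
6 | (1R,2S,4R)-1,3,3-trimethyl-1,4-bis(triethylsilyloxy)-2-[(triethylsilyloxy)methyl]cyclohexane | CC[Si](CC)(CC)OC[C@@H]1C(C)(C)[C@H](O[Si](CC)(CC)CC)CC[C@@]1(C)O[Si](CC)(CC)CC | intermediate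
7 | (1R,3R,6R)-2,2,6-trimethyl-3,6-bis(triethylsilyloxy)cyclohexane-1-carbaldehyde | O=C[C@@H]1C(C)(C)[C@H](O[Si](CC)(CC)CC)CC[C@@]1(C)O[Si](CC)(CC)CC | intermediate
8 | (1R,2R,4R)-2-[(E)-2-iodoethenyl]-1,3,3-trimethyl-1,4-bis(triethylsilyloxy)cyclohexane | I/C=C/[C@@H]1C(C)(C)[C@H](O[Si](CC)(CC)CC)CC[C@@]1(C)O[Si](CC)(CC)CC | intermediate
9 | 2,5-dimethoxyterephthalaldehyde | COc1cc(C=O)c(OC)cc1C=O | starting material
10 | 2,5-dimethoxy-1,4-benzenedimethanol | COc1cc(CO)c(OC)cc1CO | intermediate
11 | 1,4-bis[(tert-butyldimethylsilyloxy)methyl]-2,5-dimethoxybenzene | COc1cc(CO[Si](C)(C)C(C)(C)C)c(OC)cc1CO[Si](C)(C)C(C)(C)C | intermediate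
12 | 2,5-bis[(tert-butyldimethylsilyloxy)methyl]-1,4-benzoquinone | O=C1C=C(CO[Si](C)(C)C(C)(C)C)C(=O)C=C1CO[Si](C)(C)C(C)(C)C | intermediate
13 | cyclopentadiene (freshly cracked from the dimer) | C1=CCC=C1 | starting material
14 | endo adduct, 2,5-bis[(tert-butyldimethylsilyloxy)methyl]tricyclo[6.2.1.0(2,7)]undeca-4,9-diene-3,6-dione | CC(C)(C)[Si](C)(C)OCC1=CC(=O)[C@]2(CO[Si](C)(C)C(C)(C)C)[C@@H]3C=C[C@@H](C3)[C@@H]2C1=O | intermediate
15 | exo-4,5-epoxide of 14 | CC(C)(C)[Si](C)(C)OC[C@]12O[C@H]1C(=O)[C@]3(CO[Si](C)(C)C(C)(C)C)[C@@H]4C=C[C@@H](C4)[C@@H]3C2=O | intermediate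
16 | endo,endo-3,6-diol of 15 | CC(C)(C)[Si](C)(C)OC[C@]12O[C@H]1[C@H](O)[C@]3(CO[Si](C)(C)C(C)(C)C)[C@@H]4C=C[C@@H](C4)[C@@H]3[C@@H]2O | intermediate
17 | 3,6-bis(tert-butyldimethylsilyl) ether of 16 | CC(C)(C)[Si](C)(C)OC[C@]12O[C@H]1[C@H](O[Si](C)(C)C(C)(C)C)[C@]3(CO[Si](C)(C)C(C)(C)C)[C@@H]4C=C[C@@H](C4)[C@@H]3[C@@H]2O[Si](C)(C)C(C)(C)C | intermediate
18 | (1S,2S,5R,6S)-2,5-bis(tert-butyldimethylsilyloxy)-1,4-bis[(tert-butyldimethylsilyloxy)methyl]-7-oxabicyclo[4.1.0]hept-3-ene | CC(C)(C)[Si](C)(C)OC[C@]12O[C@H]1[C@H](O[Si](C)(C)C(C)(C)C)C(CO[Si](C)(C)C(C)(C)C)=C[C@@H]2O[Si](C)(C)C(C)(C)C | intermediate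
19 | [(1S,2S,5R,6S)-2,5-bis(tert-butyldimethylsilyloxy)-7-oxabicyclo[4.1.0]hept-3-ene-1,4-diyl]dimethanol | OC[C@]12O[C@H]1[C@H](O[Si](C)(C)C(C)(C)C)C(CO)=C[C@@H]2O[Si](C)(C)C(C)(C)C | intermediate
20 | [(1S,2S,5R,6S)-2,5-bis(tert-butyldimethylsilyloxy)-4-[(tert-butyldimethylsilyloxy)methyl]-7-oxabicyclo[4.1.0]hept-3-en-1-yl]methanol | OC[C@]12O[C@H]1[C@H](O[Si](C)(C)C(C)(C)C)C(CO[Si](C)(C)C(C)(C)C)=C[C@@H]2O[Si](C)(C)C(C)(C)C | intermediate
21 | (1S,2S,5R,6S)-2,5-bis(tert-butyldimethylsilyloxy)-4-[(tert-butyldimethylsilyloxy)methyl]-7-oxabicyclo[4.1.0]hept-3-ene-1-carbaldehyde | O=C[C@]12O[C@H]1[C@H](O[Si](C)(C)C(C)(C)C)C(CO[Si](C)(C)C(C)(C)C)=C[C@@H]2O[Si](C)(C)C(C)(C)C | intermediate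
22 | propyne | CC#C | starting material
23 | (E)-alkenyllithium from 8 | [Li]/C=C/[C@@H]1C(C)(C)[C@H](O[Si](CC)(CC)CC)CC[C@@]1(C)O[Si](CC)(CC)CC | intermediate
24 | (E)-alkenylcopper from 23 (MgBr2 complex) | [Cu]/C=C/[C@@H]1C(C)(C)[C@H](O[Si](CC)(CC)CC)CC[C@@]1(C)O[Si](CC)(CC)CC | intermediate
25 | (1Z,3E)-2-methyldienylcopper (copper on C8, cis to C10) | CC(=C/[Cu])/C=C/[C@@H]1C(C)(C)[C@H](O[Si](CC)(CC)CC)CC[C@@]1(C)O[Si](CC)(CC)CC | intermediate
26 | lithium (1Z,3E)-dienyl(2-thienyl)cuprate | [Li+].CC(=C/[Cu-]c1cccs1)/C=C/[C@@H]1C(C)(C)[C@H](O[Si](CC)(CC)CC)CC[C@@]1(C)O[Si](CC)(CC)CC | intermediate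
27 | pentasilyl ether of the target, (S)-configured free hydroxyl at C7, (8Z,10E)-diene | CC(=C/[C@H](O)[C@]12O[C@H]1[C@H](O[Si](C)(C)C(C)(C)C)C(CO[Si](C)(C)C(C)(C)C)=C[C@@H]2O[Si](C)(C)C(C)(C)C)/C=C/[C@@H]1C(C)(C)[C@H](O[Si](CC)(CC)CC)CC[C@@]1(C)O[Si](CC)(CC)CC | intermediate
28 | target | CC(=C/[C@H](O)[C@]12O[C@H]1[C@H](O)C(CO)=C[C@@H]2O)/C=C/[C@@H]1C(C)(C)[C@H](O)CC[C@@]1(C)O | target

**Count and risks**

Total: 20 steps. Longest linear sequence: 13 steps (9 to 28, steps 8–20); the terpene branch has 7 steps before the union.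

Step 19 (proposed new method). The alkenyl group may fail to add across the substituted alkyne, the dienylcopper may transfer sluggishly to the aldehyde, or the facial selectivity at C7 may be poor. The fallback sets out from 8 and 22 and rejoins the route at 27, using known reactions only. Propyne 22 would be bromoborated with BBr3 (CH2Cl2, −78 °C; syn addition, boron terminal) to (Z)-(2-bromoprop-1-enyl)dibromoborane F1 and esterified with pinacol to the (Z)-2-bromopropenyl pinacolboronate F2. Iodide 8 would be taken through alkenyllithium 23 and ZnBr2 to the alkenylzinc bromide F3, which is joined to F2 at the C–Br bond by Negishi coupling (Pd(PtBu3)2, THF) with retention to give the (1Z,3E)-dienylboronate F4. I2/NaOH would convert F4 with retention into the (1Z,3E)-dienyl iodide F5. Halogen–lithium exchange (tBuLi, Et2O, −78 °C) would give the dienyllithium F6, which is added to aldehyde 21 precomplexed with MgBr2·OEt2 to give 27 under the same chelation control.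

Step 11. Enantiofacial selectivity may be poor, or the silyl ether oxygens may inhibit the catalyst. The fallback sets out from 12 and 13 and rejoins at 16. The two would be combined without catalyst (toluene, 0 °C → rt) to give racemic 14, which is carried through steps 12 and 13 to racemic 16. Kinetic resolution with Amano lipase PS and vinyl acetate in tert-butyl methyl ether would acetylate one enantiomer at the less hindered hydroxyl, the one next to the ring-fusion CH. If that is the wanted antipode, its monoacetate F7 is separated and methanolysed (K2CO3, MeOH) to 16; if not, the unreacted enantiomer is 16 itself.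

Step 17. Site selectivity between the two primary hydroxyls may be poor, giving double silylation or silylation at the wrong oxygen. The fallback sets out from 19 and rejoins at 21, bypassing 20, and uses chemoselective oxidation instead of selective protection. MnO2 (CH2Cl2) would oxidize only the allylic hydroxyl to the hydroxy enal F8. The remaining neopentylic hydroxyl would be silylated (Et3SiCl, imidazole) to the triethylsilyl ether F9. The enal would be reduced (NaBH4, CeCl3·7H2O, MeOH) to the allylic alcohol F10 and silylated (TBSCl, imidazole) to the mixed silyl ether F11. Swern oxidation would then convert the primary triethylsilyl ether of F11 directly into aldehyde 21.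

**Further compounds**

F1 | step 19 | (Z)-(2-bromoprop-1-en-1-yl)dibromoborane | C/C(Br)=C/B(Br)Br
F2 | step 19 | (Z)-2-(2-bromoprop-1-en-1-yl)-4,4,5,5-tetramethyl-1,3,2-dioxaborolane | C/C(Br)=C/B1OC(C)(C)C(C)(C)O1
F3 | step 19 | (E)-alkenylzinc bromide from 8 | Br[Zn]/C=C/[C@@H]1C(C)(C)[C@H](O[Si](CC)(CC)CC)CC[C@@]1(C)O[Si](CC)(CC)CC
F4 | step 19 | (1Z,3E)-dienyl pinacolboronate | CC(=C/B1OC(C)(C)C(C)(C)O1)/C=C/[C@@H]1C(C)(C)[C@H](O[Si](CC)(CC)CC)CC[C@@]1(C)O[Si](CC)(CC)CC
F5 | step 19 | (1Z,3E)-dienyl iodide | CC(=C/I)/C=C/[C@@H]1C(C)(C)[C@H](O[Si](CC)(CC)CC)CC[C@@]1(C)O[Si](CC)(CC)CC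
F6 | step 19 | (1Z,3E)-dienyllithium | CC(=C/[Li])/C=C/[C@@H]1C(C)(C)[C@H](O[Si](CC)(CC)CC)CC[C@@]1(C)O[Si](CC)(CC)CC
F7 | step 11 | 6-O-acetate of diol 16 | CC(C)(C)[Si](C)(C)OC[C@]12O[C@H]1[C@H](O)[C@]3(CO[Si](C)(C)C(C)(C)C)[C@@H]4C=C[C@@H](C4)[C@@H]3[C@@H]2OC(C)=O
F8 | step 17 | hydroxy enal (C4 formyl, C1 hydroxymethyl) | OC[C@]12O[C@H]1[C@H](O[Si](C)(C)C(C)(C)C)C(C=O)=C[C@@H]2O[Si](C)(C)C(C)(C)C
F9 | step 17 | triethylsilyl ether of F8 | CC[Si](CC)(CC)OC[C@]12O[C@H]1[C@H](O[Si](C)(C)C(C)(C)C)C(C=O)=C[C@@H]2O[Si](C)(C)C(C)(C)C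
F10 | step 17 | allylic alcohol from F9 | CC[Si](CC)(CC)OC[C@]12O[C@H]1[C@H](O[Si](C)(C)C(C)(C)C)C(CO)=C[C@@H]2O[Si](C)(C)C(C)(C)C
F11 | step 17 | tert-butyldimethylsilyl ether of F10 | CC[Si](CC)(CC)OC[C@]12O[C@H]1[C@H](O[Si](C)(C)C(C)(C)C)C(CO[Si](C)(C)C(C)(C)C)=C[C@@H]2O[Si](C)(C)C(C)(C)C
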